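**Retrosynthetic overview**

- Feature: the only stereocentre is C2 of the dihydropyranone ring C. It carries O1, H and C1' of the 3,4-dimethoxyphenyl ring B and lies β to the C4 ketone, so it corresponds to the β-carbon of the flat C2=C3–C4=O enone of a chromone.
- Disconnection 1 (last C–C bond): C2–C1', made by ligand-controlled conjugate arylation of the 7-O-MOM-6,8-diprenylchromone with 3,4-dimethoxyphenylboronic acid. The MOM ether then comes off under mild acid.
- Disconnection 2: the prenyl chains at C6 and C8, made by twofold Stille coupling of the 6,8-diiodochromone with prenyltributylstannane.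
- Disconnection 3: O1–C2 and C2–C3 of ring C, made by enaminone formation with DMF dimethyl acetal and ring closure on 3,5-diiodo-2,4-dihydroxyacetophenone with its 4-OH masked.
- Ring order: ring A is bought, ring C is closed second, ring B is attached last.

Key step: step 6

Assumption: the (S,S)-diene ligand is taken to induce the same spatial sense as it does with 2-cyclohexenone, which corresponds to 2S here. Both antipodes are sold, so the other one would be used if a CD check of 10 pointed to 2R.

**Step 1**
Reactants: 1 2,4-dihydroxyacetophenone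
Product: 2 1-(2,4-dihydroxy-3,5-diiodophenyl)ethanone
Conditions: NIS (2.1 equiv), p-TsOH·H2O (0.1 equiv), MeCN, 0 °C to rt, dark
Reagents that add atoms: N-iodosuccinimide, O=C1CCC(=O)N1I
Why: Electrophilic aromatic iodination: C3 and C5 are each ortho or para to both hydroxyl groups and are the only strongly activated positions, whereas C6 is meta to both and next to the acetyl group, so two equivalents of the iodonium source should stop at the 3,5-diiodide.

**Step 2**
Reactants: 2 1-(2,4-dihydroxy-3,5-diiodophenyl)ethanone
Product: 3 1-[2-hydroxy-3,5-diiodo-4-(methoxymethoxy)phenyl]ethanone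
Conditions: MOMCl (1.1 equiv), K2CO3 (1.5 equiv), acetone, 0 °C to rt
Reagents that add atoms: chloromethyl methyl ether, COCCl
Why: Williamson-type O-alkylation under weak base: the 4-OH, para to the acetyl group and flanked by two iodines, is free and the more acidic, while the 2-OH is tied up in a hydrogen bond to the ketone oxygen, so one equivalent of the small electrophile should react at O4 only.

**Step 3**
Reactants: 3 1-[2-hydroxy-3,5-diiodo-4-(methoxymethoxy)phenyl]ethanone; 4 N,N-dimethylformamide dimethyl acetal
Product: 5 (E)-3-(dimethylamino)-1-[2-hydroxy-3,5-diiodo-4-(methoxymethoxy)phenyl]prop-2-en-1-one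
Conditions: 4 (2 equiv), toluene, 85 °C
Reagents that add atoms: N,N-dimethylformamide dimethyl acetal (4), COC(OC)N(C)C
Why: Condensation of a methyl ketone with an amide acetal (enaminone formation), a reaction that 3,5-dihalo-2-hydroxyacetophenones undergo readily; the acetal carbon of 4 becomes the future C2 of ring C, and the push-pull alkene settles in the E geometry.

**Step 4**
Reactants: 5 (E)-3-(dimethylamino)-1-[2-hydroxy-3,5-diiodo-4-(methoxymethoxy)phenyl]prop-2-en-1-one
Product: 6 6,8-diiodo-7-(methoxymethoxy)-4H-chromen-4-one
Conditions: glacial AcOH, 60 °C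
Reagents that add atoms: none
Why: Acid-promoted addition–elimination (6-endo oxa-Michael attack of the 2-OH on the protonated enaminone carbon, then loss of dimethylamine) closes ring C; acetic acid is strong enough to hold the amine as its salt and so block the reverse ring opening, but too weak to ionise the aryl methoxymethyl acetal.

**Step 5**
Reactants: 6 6,8-diiodo-7-(methoxymethoxy)-4H-chromen-4-one; 7 tributyl(3-methylbut-2-enyl)stannane
Product: 8 7-(methoxymethoxy)-6,8-bis(3-methylbut-2-enyl)-4H-chromen-4-one
Conditions: 7 (2.6 equiv), Pd(PPh3)4 (10 mol %), degassed DMF, 95 °C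
Reagents that add atoms: tributyl(3-methylbut-2-enyl)stannane (7), CC(C)=CC[Sn](CCCC)(CCCC)CCCC
Why: Twofold Stille coupling: zerovalent palladium inserts into each aryl–iodine bond, the allylic stannane hands over the prenyl group, and reductive elimination from the aryl(prenyl)palladium complex occurs at the unsubstituted CH2 terminus to give the linear chains, while the neutral medium leaves the chromone enone and the acetal alone.

**Step 6**
Reactants: 8 7-(methoxymethoxy)-6,8-bis(3-methylbut-2-enyl)-4H-chromen-4-one; 9 3,4-dimethoxyphenylboronic acid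
Product: 10 (2S)-2-(3,4-dimethoxyphenyl)-7-(methoxymethoxy)-6,8-bis(3-methylbut-2-enyl)-2,3-dihydro-4H-chromen-4-one
Conditions: 9 (2.5 equiv), [RhCl(C2H4)2]2 (2.5 mol %), (S,S)-Ph-bod* = (1S,4S)-2,5-diphenylbicyclo[2.2.2]octa-2,5-diene (5.5 mol %), aq KOH (10 mol %), toluene/H2O 10:1, 40 °C
Reagents that add atoms: 3,4-dimethoxyphenylboronic acid (9), COc1ccc(B(O)O)cc1OC
Why: Hayashi–Miyaura asymmetric 1,4-addition, a reaction type already established with chromones as acceptors: the hydroxorhodium–diene complex takes the aryl group from 9 by transmetalation, 8 binds through C2=C3, syn migratory insertion puts the aryl group on C2 and rhodium on C3, and water hydrolyses the resulting oxa-π-allyl rhodium enolate to 10 and the hydroxorhodium species. The new bond is C2–C1' and no ring is closed, because ring C is already in place and stays closed. C2 is the only new stereocentre and is controlled by the twofold-symmetric diene alone: one of its phenyl groups blocks the quadrant that the C4 carbonyl and fused ring A would need in one of the two enone orientations, so the aryl–rhodium bond meets a single face of the flat enone, and the (S,S) antipode is expected to give 2S. The step must choose among three alkenes, and the substrate secures this because only C2=C3 is polarised by the C4 carbonyl, whereas the trisubstituted prenyl alkenes are poor ligands for monovalent rhodium and do not insert. The MOM ether prevents a 7-phenoxide from feeding electron density into the enone, and the excess of weakly acidic boronic acid buffers the catalytic KOH. Water in the medium protonates the enolate quickly, which keeps down both β-elimination of the O1 phenoxide (ring opening to the chalcone, the racemisation channel) and a second, 1,2-addition to the C4 ketone.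

**Step 7**
Reactants: 10 (2S)-2-(3,4-dimethoxyphenyl)-7-(methoxymethoxy)-6,8-bis(3-methylbut-2-enyl)-2,3-dihydro-4H-chromen-4-one
Product: 11 (2S)-2-(3,4-dimethoxyphenyl)-7-hydroxy-6,8-bis(3-methylbut-2-enyl)-2,3-dihydro-4H-chromen-4-one (IN0946)
Conditions: HCl (cat., about 0.5 M), MeOH, 40 °C, stopped as soon as 10 is consumed
Reagents that add atoms: none
Why: Acid-catalysed transacetalisation of the phenolic methoxymethyl ether to methanol, which runs under conditions too mild to protonate the trisubstituted prenyl alkenes and leaves C2 untouched, because the retro-oxa-Michael opening to the chalcone needs an enolate and hence base.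

**Compound list**

1 | 2,4-dihydroxyacetophenone | CC(=O)c1ccc(O)cc1O | starting material
2 | 1-(2,4-dihydroxy-3,5-diiodophenyl)ethanone | CC(=O)c1cc(I)c(O)c(I)c1O | intermediate
3 | 1-[2-hydroxy-3,5-diiodo-4-(methoxymethoxy)phenyl]ethanone | CC(=O)c1cc(I)c(OCOC)c(I)c1O | intermediate
4 | N,N-dimethylformamide dimethyl acetal | COC(OC)N(C)C | starting material
5 | (E)-3-(dimethylamino)-1-[2-hydroxy-3,5-diiodo-4-(methoxymethoxy)phenyl]prop-2-en-1-one | CN(C)/C=C/C(=O)c1cc(I)c(OCOC)c(I)c1O | intermediate
6 | 6,8-diiodo-7-(methoxymethoxy)-4H-chromen-4-one | O=c1ccoc2c(I)c(OCOC)c(I)cc12 | intermediate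
7 | tributyl(3-methylbut-2-enyl)stannane | CC(C)=CC[Sn](CCCC)(CCCC)CCCC | starting material
8 | 7-(methoxymethoxy)-6,8-bis(3-methylbut-2-enyl)-4H-chromen-4-one | O=c1ccoc2c(CC=C(C)C)c(OCOC)c(CC=C(C)C)cc12 | intermediate
9 | 3,4-dimethoxyphenylboronic acid | COc1ccc(B(O)O)cc1OC | starting material
10 | (2S)-2-(3,4-dimethoxyphenyl)-7-(methoxymethoxy)-6,8-bis(3-methylbut-2-enyl)-2,3-dihydro-4H-chromen-4-one | COc1ccc([C@@H]2CC(=O)c3cc(CC=C(C)C)c(OCOC)c(CC=C(C)C)c3O2)cc1OC | intermediate
11 | (2S)-2-(3,4-dimethoxyphenyl)-7-hydroxy-6,8-bis(3-methylbut-2-enyl)-2,3-dihydro-4H-chromen-4-one (IN0946) | COc1ccc([C@@H]2CC(=O)c3cc(CC=C(C)C)c(O)c(CC=C(C)C)c3O2)cc1OC | target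

Total step count: 7. Longest linear sequence: 7 steps (1 to 11).

**Steps most likely to fail**

**Risk 1, step 6.**
- What may go wrong: the catalyst may discriminate the faces incompletely on a chromone that carries a prenyl chain next to O1. Insertion into the electron-rich enone may be slow, with protodeboronation of 9 competing. Ring C may open at the enolate stage.
- The fallback sets the stereocentre by kinetic resolution instead of face-selective C–C bond formation. It sets out from 3 and comes back at 10.
- Twofold Stille prenylation of 3 with 7 (Pd(PPh3)4, DMF, 95 °C) should give 1-[2-hydroxy-4-(methoxymethoxy)-3,5-bis(3-methylbut-2-enyl)phenyl]ethanone F1.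
- Claisen–Schmidt condensation with 3,4-dimethoxybenzaldehyde (KOH, EtOH, rt) should give (E)-3-(3,4-dimethoxyphenyl)-1-[2-hydroxy-4-(methoxymethoxy)-3,5-bis(3-methylbut-2-enyl)phenyl]prop-2-en-1-one F2.
- NaOAc in refluxing EtOH should close this chalcone by oxa-Michael addition to racemic 2-(3,4-dimethoxyphenyl)-7-(methoxymethoxy)-6,8-bis(3-methylbut-2-enyl)-2,3-dihydro-4H-chromen-4-one F3.
- Asymmetric transfer hydrogenation is then run as a kinetic resolution (RuCl(p-cymene)[(R,R)-TsDPEN], HCO2H/Et3N, EtOAc, rt, stopped near half conversion). It should reduce the 2R enantiomer, for which the catalyst preference for 4R and the substrate preference for the cis alcohol coincide, to (2R,4R)-2-(3,4-dimethoxyphenyl)-7-(methoxymethoxy)-6,8-bis(3-methylbut-2-enyl)chroman-4-ol F4.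
- The unreduced 2S ketone is 10 and would be separated by chromatography.

**Risk 2, step 5.**
- What may go wrong: the prenyl group may be transferred through its tertiary terminus, the reaction may stall after the first coupling at the doubly flanked C8 iodide, or protodeiodination may occur.
- The fallback builds each prenyl chain in two stages. It sets out from 6 and comes back at 8.
- Twofold Stille allylation with allyltributylstannane (Pd(PPh3)4, DMF, 90 °C) uses a smaller allyl group that has no regiochemical choice. It should give 6,8-diallyl-7-(methoxymethoxy)-4H-chromen-4-one F5.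
- Twofold olefin cross-metathesis with excess 2-methylbut-2-ene (second-generation Grubbs catalyst, CH2Cl2, 40 °C) should turn both allyl groups into prenyl groups and deliver 8. The electron-poor C2=C3 alkene of the chromone is not expected to take part.

**Risk 3, step 7.**
- What may go wrong: acid may promote addition of the freed 7-OH, or of methanol, across a neighbouring prenyl alkene before the acetal is fully cleaved.
- The fallback replaces the acid-labile acetal with a fluoride-labile silyl ether. It sets out from 5 and comes back at 11. The same detour also removes the need to keep the acetal alive in step 4.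
- HCl in MeOH at rt should close ring C of 5 and strip the acetal in one operation, at a stage with no prenyl group and no stereocentre, to give 7-hydroxy-6,8-diiodo-4H-chromen-4-one F6.
- TBSCl and imidazole in DMF should give 7-(tert-butyldimethylsilyloxy)-6,8-diiodo-4H-chromen-4-one F7.
- Twofold Stille coupling with 7 as in step 5 should give 7-(tert-butyldimethylsilyloxy)-6,8-bis(3-methylbut-2-enyl)-4H-chromen-4-one F8.
- Conjugate arylation with 9 under the conditions of step 6 should give (2S)-7-(tert-butyldimethylsilyloxy)-2-(3,4-dimethoxyphenyl)-6,8-bis(3-methylbut-2-enyl)-2,3-dihydro-4H-chromen-4-one F9.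
- TBAF buffered with AcOH (THF, 0 °C) should release 11 without acid and without free base.

**Further compounds**

F1 | step 6 | 1-[2-hydroxy-4-(methoxymethoxy)-3,5-bis(3-methylbut-2-enyl)phenyl]ethanone | CC(=O)c1cc(CC=C(C)C)c(OCOC)c(CC=C(C)C)c1O
F2 | step 6 | (E)-3-(3,4-dimethoxyphenyl)-1-[2-hydroxy-4-(methoxymethoxy)-3,5-bis(3-methylbut-2-enyl)phenyl]prop-2-en-1-one | COc1ccc(/C=C/C(=O)c2cc(CC=C(C)C)c(OCOC)c(CC=C(C)C)c2O)cc1OC
F3 | step 6 | racemic 2-(3,4-dimethoxyphenyl)-7-(methoxymethoxy)-6,8-bis(3-methylbut-2-enyl)-2,3-dihydro-4H-chromen-4-one | COc1ccc(C2CC(=O)c3cc(CC=C(C)C)c(OCOC)c(CC=C(C)C)c3O2)cc1OC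
F4 | step 6 | (2R,4R)-2-(3,4-dimethoxyphenyl)-7-(methoxymethoxy)-6,8-bis(3-methylbut-2-enyl)chroman-4-ol | COc1ccc([C@H]2C[C@@H](O)c3cc(CC=C(C)C)c(OCOC)c(CC=C(C)C)c3O2)cc1OC
F5 | step 5 | 6,8-diallyl-7-(methoxymethoxy)-4H-chromen-4-one | O=c1ccoc2c(CC=C)c(OCOC)c(CC=C)cc12
F6 | step 7 | 7-hydroxy-6,8-diiodo-4H-chromen-4-one | O=c1ccoc2c(I)c(O)c(I)cc12
F7 | step 7 | 7-(tert-butyldimethylsilyloxy)-6,8-diiodo-4H-chromen-4-one | O=c1ccoc2c(I)c(O[Si](C)(C)C(C)(C)C)c(I)cc12
F8 | step 7 | 7-(tert-butyldimethylsilyloxy)-6,8-bis(3-methylbut-2-enyl)-4H-chromen-4-one | O=c1ccoc2c(CC=C(C)C)c(O[Si](C)(C)C(C)(C)C)c(CC=C(C)C)cc12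
F9 | step 7 | (2S)-7-(tert-butyldimethylsilyloxy)-2-(3,4-dimethoxyphenyl)-6,8-bis(3-methylbut-2-enyl)-2,3-dihydro-4H-chromen-4-one | COc1ccc([C@@H]2CC(=O)c3cc(CC=C(C)C)c(O[Si](C)(C)C(C)(C)C)c(CC=C(C)C)c3O2)cc1OC
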